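**Retrosynthetic overview**
- The 7-O-sulfate is installed last but one, on a flavone whose 5-, 8-, 3'- and 4'-OH are benzyl ethers and whose 7-OH alone is free; hydrogenolysis then frees the four phenols.
- Ring C (the pyranone) comes from acid unmasking and I2/DMSO oxidative cyclisation of a chalcone. The chalcone comes from an intermolecular Claisen–Schmidt aldol condensation of a ring A acetophenone with 3,4-bis(benzyloxy)benzaldehyde (ring B).
- The ring A acetophenone (2,4-di-OMOM, 3,6-di-OBn) comes from the symmetric 2,5-bis(benzyloxy)-1,3-bis(methoxymethoxy)benzene by ortho-lithiation, acetaldehyde addition and oxidation.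
- The symmetric arene comes from 3,4,5-trihydroxybenzaldehyde: selective 4-O-benzylation, bis-MOM protection, Baeyer–Villiger (CHO to OH), benzylation.
- Ring order: rings A and B are bought as benzene units; ring C is the only ring formed, after the aldol C–C bond.

Assumption: the target has no stereocentre, so there is no enantiomer to control; it is drawn as the free hydrogen sulfate and is delivered in that protonation state (the sodium salt 17 is the form to store).

**Step 1**
Reactants: 1 3,4,5-trihydroxybenzaldehyde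
Product: 2 4-(benzyloxy)-3,5-dihydroxybenzaldehyde
Conditions: BnBr (1.0 equiv), NaHCO3 (1.5 equiv), NaI (0.1 equiv), DMF, 40 °C, N2
Reagents that add atoms: benzyl bromide, BrCc1ccccc1
Why: Williamson etherification under weak-base control, in which NaHCO3 ionises only the 4-OH (para to the formyl group and the most acidic), so the single benzyl group goes onto the central oxygen.

**Step 2**
Reactants: 2 4-(benzyloxy)-3,5-dihydroxybenzaldehyde
Product: 3 4-(benzyloxy)-3,5-bis(methoxymethoxy)benzaldehyde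
Conditions: MOMCl (3 equiv), i-Pr2NEt (4 equiv), CH2Cl2, 0 °C to rt
Reagents that add atoms: chloromethyl methyl ether, COCCl
Why: O-alkylation of the two remaining, equivalent phenols with an α-chloro ether gives MOM acetals that survive peracid, base and organolithium.

**Step 3**
Reactants: 3 4-(benzyloxy)-3,5-bis(methoxymethoxy)benzaldehyde
Product: 5 4-(benzyloxy)-3,5-bis(methoxymethoxy)phenol, via aryl formate 4 (not isolated)
Conditions: mCPBA (1.5 equiv), CH2Cl2, rt; then K2CO3 (0.2 equiv), MeOH, rt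
Reagents that add atoms: 3-chloroperoxybenzoic acid, O=C(OO)c1cccc(Cl)c1
Why: Baeyer–Villiger (Dakin-type) oxidation, in which the electron-rich para-alkoxyaryl group migrates to give the formate, and mild methanolysis then frees the phenol.

**Step 4**
Reactants: 5 4-(benzyloxy)-3,5-bis(methoxymethoxy)phenol
Product: 6 2,5-bis(benzyloxy)-1,3-bis(methoxymethoxy)benzene
Conditions: BnBr (1.2 equiv), K2CO3 (2 equiv), DMF, rt
Reagents that add atoms: benzyl bromide, BrCc1ccccc1
Why: Williamson etherification of the only free phenol gives a C2-symmetric arene whose two remaining ring C–H positions are equivalent.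

**Step 5**
Reactants: 6 2,5-bis(benzyloxy)-1,3-bis(methoxymethoxy)benzene
Product: 8 1-[3,6-bis(benzyloxy)-2,4-bis(methoxymethoxy)phenyl]ethan-1-ol (racemic), via aryllithium 7 (not isolated)
Conditions: n-BuLi (1.3 equiv), THF, 0 °C, 1 h; then CH3CHO (3 equiv), −78 °C to 0 °C; then H2O
Reagents that add atoms: acetaldehyde, CC=O
Why: Directed ortho-metalation at the only ring C–H, which is flanked by OMOM and OBn, followed by 1,2-addition to acetaldehyde; the carbinol centre forms racemic and is removed in step 6.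

**Step 6**
Reactants: 8 1-[3,6-bis(benzyloxy)-2,4-bis(methoxymethoxy)phenyl]ethan-1-ol
Product: 9 1-[3,6-bis(benzyloxy)-2,4-bis(methoxymethoxy)phenyl]ethan-1-one
Conditions: Dess–Martin periodinane (1.3 equiv), pyridine (3 equiv), CH2Cl2, 0 °C to rt
Reagents that add atoms: none
Why: Dess–Martin oxidation of the hindered secondary benzylic alcohol under buffered, near-neutral conditions leaves the MOM and benzyl ethers untouched.

**Step 7**
Reactants: 9 1-[3,6-bis(benzyloxy)-2,4-bis(methoxymethoxy)phenyl]ethan-1-one; 10 3,4-bis(benzyloxy)benzaldehyde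
Product: 12 (2E)-1-[3,6-bis(benzyloxy)-2,4-bis(methoxymethoxy)phenyl]-3-[3,4-bis(benzyloxy)phenyl]prop-2-en-1-one, via aldol adduct 11 (not isolated)
Conditions: 10 (1.2 equiv), KOH (50% aq, 10 equiv), EtOH/THF, rt, 24–48 h; then aq NH4Cl
Reagents that add atoms: none
Why: Claisen–Schmidt crossed aldol condensation between the only enolisable partner (the methyl ketone) and a non-enolisable aldehyde; E1cB dehydration removes the racemic aldol centre and gives the thermodynamic E-enone.

**Step 8**
Reactants: 12 (2E)-1-[3,6-bis(benzyloxy)-2,4-bis(methoxymethoxy)phenyl]-3-[3,4-bis(benzyloxy)phenyl]prop-2-en-1-one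
Product: 15 5,8-bis(benzyloxy)-2-[3,4-bis(benzyloxy)phenyl]-7-hydroxy-4H-chromen-4-one, via dihydroxychalcone 13 (not isolated), via flavanone 14 (not isolated)
Conditions: conc. HCl (cat.), MeOH/THF, 55 °C; evaporate; then I2 (0.1 equiv), DMSO, 120 °C; aq Na2S2O3 wash
Reagents that add atoms: none
Why: Acid-catalysed acetal exchange removes both MOM groups, then the only ortho-OH closes ring C by oxa-Michael addition and iodine-catalysed dehydrogenation with DMSO as terminal oxidant, which fixes the 5,7,8 pattern and destroys the racemic flavanone centre.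

**Step 9**
Reactants: 15 5,8-bis(benzyloxy)-2-[3,4-bis(benzyloxy)phenyl]-7-hydroxy-4H-chromen-4-one
Product: 16 sodium 5,8-bis(benzyloxy)-2-[3,4-bis(benzyloxy)phenyl]-4-oxo-4H-chromen-7-yl sulfate
Conditions: SO3·pyridine (5 equiv), pyridine, 50 °C; then aq NaHCO3; silica gel, CH2Cl2/MeOH
Reagents that add atoms: sulfur trioxide–pyridine complex, [O-]S(=O)(=O)[n+]1ccccc1; sodium hydrogen carbonate, [Na+].OC([O-])=O
Why: O-sulfation with SO3·pyridine can only occur at the 7-OH because every other phenol is a benzyl ether, and the sodium salt is stable and chromatographable.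

**Step 10**
Reactants: 16 sodium 5,8-bis(benzyloxy)-2-[3,4-bis(benzyloxy)phenyl]-4-oxo-4H-chromen-7-yl sulfate
Product: 18 2-(3,4-dihydroxyphenyl)-5,8-dihydroxy-4-oxo-4H-chromen-7-yl hydrogen sulfate (8-hydroxyluteolin 7-sulfate), via sodium salt 17 (not isolated)
Conditions: H2 (1 atm), 10% Pd/C, MeOH/THF, rt; filter under Ar; then 0.1 M aq HCl (1.0 equiv), 0 °C; C18 desalting, freeze-drying
Reagents that add atoms: none
Why: Catalytic hydrogenolysis cleaves the four benzyl C–O bonds while the aryl sulfate and the flavone C2=C3 bond are inert, and one equivalent of cold acid protonates the sulfate faster than it hydrolyses.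

**Compound list**
1 | 3,4,5-trihydroxybenzaldehyde | O=Cc1cc(O)c(O)c(O)c1 | starting material
2 | 4-(benzyloxy)-3,5-dihydroxybenzaldehyde | O=Cc1cc(O)c(OCc2ccccc2)c(O)c1 | intermediate
3 | 4-(benzyloxy)-3,5-bis(methoxymethoxy)benzaldehyde | O=Cc1cc(OCOC)c(OCc2ccccc2)c(OCOC)c1 | intermediate
4 | 4-(benzyloxy)-3,5-bis(methoxymethoxy)phenyl formate | O=COc1cc(OCOC)c(OCc2ccccc2)c(OCOC)c1 | intermediate
5 | 4-(benzyloxy)-3,5-bis(methoxymethoxy)phenol | Oc1cc(OCOC)c(OCc2ccccc2)c(OCOC)c1 | intermediate
6 | 2,5-bis(benzyloxy)-1,3-bis(methoxymethoxy)benzene | COCOc1cc(OCc2ccccc2)cc(OCOC)c1OCc1ccccc1 | intermediate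
7 | [3,6-bis(benzyloxy)-2,4-bis(methoxymethoxy)phenyl]lithium | [Li]c1c(OCOC)c(OCc2ccccc2)c(OCOC)cc1OCc1ccccc1 | intermediate
8 | 1-[3,6-bis(benzyloxy)-2,4-bis(methoxymethoxy)phenyl]ethan-1-ol (racemic) | CC(O)c1c(OCOC)c(OCc2ccccc2)c(OCOC)cc1OCc1ccccc1 | intermediate
9 | 1-[3,6-bis(benzyloxy)-2,4-bis(methoxymethoxy)phenyl]ethan-1-one | CC(=O)c1c(OCOC)c(OCc2ccccc2)c(OCOC)cc1OCc1ccccc1 | intermediate
10 | 3,4-bis(benzyloxy)benzaldehyde | O=Cc1ccc(OCc2ccccc2)c(OCc2ccccc2)c1 | starting material
11 | 1-[3,6-bis(benzyloxy)-2,4-bis(methoxymethoxy)phenyl]-3-[3,4-bis(benzyloxy)phenyl]-3-hydroxypropan-1-one (racemic) | O=C(CC(O)c1ccc(OCc2ccccc2)c(OCc2ccccc2)c1)c1c(OCOC)c(OCc2ccccc2)c(OCOC)cc1OCc1ccccc1 | intermediate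
12 | (2E)-1-[3,6-bis(benzyloxy)-2,4-bis(methoxymethoxy)phenyl]-3-[3,4-bis(benzyloxy)phenyl]prop-2-en-1-one | O=C(/C=C/c1ccc(OCc2ccccc2)c(OCc2ccccc2)c1)c1c(OCOC)c(OCc2ccccc2)c(OCOC)cc1OCc1ccccc1 | intermediate
13 | (2E)-1-[3,6-bis(benzyloxy)-2,4-dihydroxyphenyl]-3-[3,4-bis(benzyloxy)phenyl]prop-2-en-1-one | O=C(/C=C/c1ccc(OCc2ccccc2)c(OCc2ccccc2)c1)c1c(O)c(OCc2ccccc2)c(O)cc1OCc1ccccc1 | intermediate
14 | 5,8-bis(benzyloxy)-2-[3,4-bis(benzyloxy)phenyl]-7-hydroxy-2,3-dihydro-4H-chromen-4-one (racemic) | O=C1CC(c2ccc(OCc3ccccc3)c(OCc3ccccc3)c2)Oc2c(OCc3ccccc3)c(O)cc(OCc3ccccc3)c21 | intermediate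
15 | 5,8-bis(benzyloxy)-2-[3,4-bis(benzyloxy)phenyl]-7-hydroxy-4H-chromen-4-one | O=c1cc(-c2ccc(OCc3ccccc3)c(OCc3ccccc3)c2)oc2c(OCc3ccccc3)c(O)cc(OCc3ccccc3)c12 | intermediate
16 | sodium 5,8-bis(benzyloxy)-2-[3,4-bis(benzyloxy)phenyl]-4-oxo-4H-chromen-7-yl sulfate | O=c1cc(-c2ccc(OCc3ccccc3)c(OCc3ccccc3)c2)oc2c(OCc3ccccc3)c(OS(=O)(=O)[O-])cc(OCc3ccccc3)c12.[Na+] | intermediate
17 | sodium 2-(3,4-dihydroxyphenyl)-5,8-dihydroxy-4-oxo-4H-chromen-7-yl sulfate | O=c1cc(-c2ccc(O)c(O)c2)oc2c(O)c(OS(=O)(=O)[O-])cc(O)c12.[Na+] | intermediate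
18 | 8-hydroxyluteolin 7-sulfate, 2-(3,4-dihydroxyphenyl)-5,8-dihydroxy-4-oxo-4H-chromen-7-yl hydrogen sulfate | O=c1cc(-c2ccc(O)c(O)c2)oc2c(O)c(OS(=O)(=O)O)cc(O)c12 | target

**Totals**
Total step count: 10. Longest linear sequence: 10 steps (1 to 18); aldehyde 10 is bought and enters at step 7.

**Steps most likely to fail, with fallbacks**

Step 5 is the most exposed, because n-BuLi may deprotonate a benzylic OCH2Ph position (leading to Wittig rearrangement) in competition with ring lithiation. The fallback sets out from 6 and comes back at 8. Bromination of 6 with N-bromosuccinimide (1.0 equiv, MeCN, 0 °C) gives 1,4-bis(benzyloxy)-2-bromo-3,5-bis(methoxymethoxy)benzene F1. Bromine–lithium exchange with n-BuLi in THF at −78 °C is complete within minutes, well below the temperature at which benzylic deprotonation matters. It gives the same aryllithium 7, which is quenched with acetaldehyde to give 8.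

Step 8 is second. The electron-rich ring A with its free 7-OH could be iodinated at C6, and HI at 120 °C could remove benzyl groups unevenly. The fallback sets out from 9 and comes back at 15, replacing the chalcone and its oxidation by an intermolecular Claisen condensation. Commercial 3,4-bis(benzyloxy)benzoic acid is converted with oxalyl chloride and catalytic DMF into 3,4-bis(benzyloxy)benzoyl chloride F2. The lithium enolate of 9 (LiN(SiMe3)2, 2.5 equiv, THF, −78 °C) is C-acylated by F2 to give 1-[3,6-bis(benzyloxy)-2,4-bis(methoxymethoxy)phenyl]-3-[3,4-bis(benzyloxy)phenyl]propane-1,3-dione F3. Warming F3 with HCl in MeOH/THF at 60 °C removes both MOM groups and cyclodehydrates the 2-hydroxy diketone directly to flavone 15, with no oxidant or iodine present.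

Step 1 is third, because mono-benzylation of an air-sensitive triphenol can give mixtures of regioisomers and over-alkylated material. The fallback sets out from 1 and comes back at 2. Peracetylation (Ac2O, pyridine) gives 5-formylbenzene-1,2,3-triyl triacetate F4. Heating F4 with BnBr, K2CO3 and KI in acetone cleaves only the acetate para to the formyl group (the best phenoxide leaving group) and benzylates that oxygen in situ, giving 2-(benzyloxy)-5-formyl-1,3-phenylene diacetate F5. Methanolysis of F5 (K2CO3, MeOH, rt) returns 2.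

**Further compounds**
F1 | step 5 | 1,4-bis(benzyloxy)-2-bromo-3,5-bis(methoxymethoxy)benzene | Brc1c(OCOC)c(OCc2ccccc2)c(OCOC)cc1OCc1ccccc1
F2 | step 8 | 3,4-bis(benzyloxy)benzoyl chloride | O=C(Cl)c1ccc(OCc2ccccc2)c(OCc2ccccc2)c1
F3 | step 8 | 1-[3,6-bis(benzyloxy)-2,4-bis(methoxymethoxy)phenyl]-3-[3,4-bis(benzyloxy)phenyl]propane-1,3-dione | O=C(CC(=O)c1ccc(OCc2ccccc2)c(OCc2ccccc2)c1)c1c(OCOC)c(OCc2ccccc2)c(OCOC)cc1OCc1ccccc1
F4 | step 1 | 5-formylbenzene-1,2,3-triyl triacetate | CC(=O)Oc1cc(C=O)cc(OC(C)=O)c1OC(C)=O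
F5 | step 1 | 2-(benzyloxy)-5-formyl-1,3-phenylene diacetate | CC(=O)Oc1cc(C=O)cc(OC(C)=O)c1OCc1ccccc1
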